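The two C–C bonds that join the lactones to the diaryl ether core are made together, in one enolate alkylation.

In each γ-butyrolactone ring, C3 (the carbon between the lactone C=O and the C4 stereocentre) carries a CH2 bonded to one benzene ring of the central diaryl ether. Cutting both C3–CH2 bonds leaves two copies of one chiral lactone and a single bis-electrophile. In the forward sense, two lithium enolates of (S)-4-(3,4-dimethoxybenzyl)butyrolactone displace the two benzylic bromides of a diaryl ether bis(bromomethyl) compound whose central phenol is masked as a benzyl ether. One operation thus makes both C–C bonds and both C3 stereocentres, each trans to its C4 benzyl group; hydrogenolysis of the benzyl ether then releases the target.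

Key step: step 8

Remark: all four stereocentres of the target are S (each lactone 3S,4S, trans), the mirror image of the arctigenin-type arrangement, so the (S)-lactone is the building block needed; MOD-DIOP means the bis(4-methoxy-3,5-dimethylphenyl)phosphino analogue of DIOP.

Step 1
Reactants: 1 3,4-dimethoxybenzaldehyde; 2 dimethyl succinate
Product: 3 (E)-4-(3,4-dimethoxyphenyl)-3-(methoxycarbonyl)but-3-enoic acid
Conditions: NaOMe, MeOH, reflux; then aq. HCl
Reagents that add atoms: none
Why: Stobbe condensation: the succinate enolate adds to the non-enolisable aldehyde and the lactonisation/ring-opening sequence of this reaction should deliver the half-ester with the free acid on the CH2 arm and the (E)-alkene (aryl trans to CO2Me), the substrate geometry that the hydrogenation needs.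

Step 2
Reactants: 3 (E)-4-(3,4-dimethoxyphenyl)-3-(methoxycarbonyl)but-3-enoic acid
Product: 4 (S)-4-(3,4-dimethoxyphenyl)-3-(methoxycarbonyl)butanoic acid
Conditions: H2 (1–5 atm), [Rh(cod)Cl]2 (cat.), (4R,5R)-MOD-DIOP (cat.), Et3N (1 equiv), MeOH, 30 °C; then dil. HCl, recrystallise
Reagents that add atoms: none
Why: Rh(I)–diphosphine asymmetric hydrogenation of an itaconate-type arylidenesuccinic half-ester, in which the carboxylate binds rhodium and the C2-symmetric ligand selects the alkene face; the (4R,5R) ligand is the antipode expected to give the (S) acid, the sense is to be checked on lactone 6 (sign of rotation, chiral HPLC) and the ligand antipode exchanged if needed, and crystallisation should raise the optical purity.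

Step 3
Reactants: 4 (S)-4-(3,4-dimethoxyphenyl)-3-(methoxycarbonyl)butanoic acid
Product: 6 (S)-4-(3,4-dimethoxybenzyl)dihydrofuran-2(3H)-one, via hydroxy acid 5 (not isolated)
Conditions: KOH (1 equiv), EtOH; CaCl2, NaBH4, −10 °C to rt; then 2 M HCl, rt to 50 °C
Reagents that add atoms: none
Why: Chemoselective ester reduction followed by acid-promoted lactonisation: with the acid held as its potassium carboxylate, calcium borohydride should reduce only the methyl ester, and acidification closes the γ-lactone from hydroxy acid 5; the stereocentre is not touched and keeps the S descriptor because CH2O takes the rank of CO2Me.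

Step 4
Reactants: 7 5-bromovanillin
Product: 8 4-(benzyloxy)-3-bromo-5-methoxybenzaldehyde
Conditions: BnBr, K2CO3, DMF, 60 °C
Reagents that add atoms: benzyl bromide, BrCc1ccccc1
Why: Williamson ether synthesis on an acidic para-formyl phenoxide; the benzyl ether should survive the copper coupling, the hydride, PBr3 and enolate steps and is removed by hydrogenolysis at the end.

Step 5
Reactants: 8 4-(benzyloxy)-3-bromo-5-methoxybenzaldehyde; 9 vanillin (1.5 equiv)
Product: 10 4-(benzyloxy)-3-(4-formyl-2-methoxyphenoxy)-5-methoxybenzaldehyde
Conditions: CuI (20 mol%), N,N-dimethylglycine·HCl (40 mol%), Cs2CO3, 1,4-dioxane, 100 °C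
Reagents that add atoms: none
Why: Ullmann diaryl ether synthesis (ligand-accelerated Cu(I) coupling of a phenoxide with an aryl bromide); neither aldehyde is enolisable, the benzyl ether is inert, and the single C–Br bond fixes where the oxygen is attached.

Step 6
Reactants: 10 4-(benzyloxy)-3-(4-formyl-2-methoxyphenoxy)-5-methoxybenzaldehyde
Product: 11 [4-(benzyloxy)-3-[4-(hydroxymethyl)-2-methoxyphenoxy]-5-methoxyphenyl]methanol
Conditions: NaBH4, MeOH/THF, 0 °C to rt
Reagents that add atoms: none
Why: Borohydride reduction of two aryl aldehydes to benzylic alcohols; the ethers are inert to the reagent.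

Step 7
Reactants: 11 [4-(benzyloxy)-3-[4-(hydroxymethyl)-2-methoxyphenoxy]-5-methoxyphenyl]methanol
Product: 12 2-(benzyloxy)-5-(bromomethyl)-1-[4-(bromomethyl)-2-methoxyphenoxy]-3-methoxybenzene
Conditions: PBr3 (0.8 equiv), CH2Cl2, 0 °C, 30 min; ice-water work-up; used crude at once
Reagents that add atoms: phosphorus tribromide, BrP(Br)Br
Why: Bromination of electron-rich benzylic alcohols through their phosphite esters, the usual entry to alkoxybenzyl bromides; short contact at 0 °C should spare the aryl benzyl ether, and the labile dibromide is not stored.

Step 8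
Reactants: 6 (S)-4-(3,4-dimethoxybenzyl)dihydrofuran-2(3H)-one (2.4 equiv); 12 2-(benzyloxy)-5-(bromomethyl)-1-[4-(bromomethyl)-2-methoxyphenoxy]-3-methoxybenzene (1 equiv)
Product: 14 O-benzyl ether of the target, via lithium enolate 13 (not isolated)
Conditions: 6, LiHMDS (2.4 equiv), THF, −78 °C; then 12 in THF/DMPU added, −78 to −40 °C; aq. NH4Cl
Reagents that add atoms: none
Why: LiHMDS removes a C3 proton of 6 to give the planar lithium enolate 13, whose C3 carbon displaces bromide from each ArCH2Br of 12 in an SN2 step, so the two C3–CH2 bonds form one after the other and no ring is closed. The closest known reaction is the trans-selective α-benzylation of β-benzyl-γ-butyrolactone enolates with alkoxybenzyl bromides, the standard entry to dibenzylbutyrolactone lignans, applied here at both ends of one electrophile. Each new C3 stereocentre is controlled by the neighbouring (S)-C4 centre (1,2-induction): the 3,4-dimethoxybenzyl group covers one face of the five-membered enolate, the bromide enters anti, and the (3S,4S) trans lactone should result at both ends because the two sites are remote and meet the same enantiomer of the nucleophile. The step needs trans selectivity, C- over O-alkylation, a single alkylation per C3 and complete reaction of both arms; these should be secured respectively by the substrate bias, by the soft primary benzylic bromide, by the hindrance of the now tertiary C3, and by keeping the enolate in excess (12 added to 13) with DMPU to break up its aggregates. Neither bromide has a β-hydrogen, so elimination cannot compete, and since trans is also the more stable arrangement, proton exchange at C3 would not erode the outcome.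

Step 9
Reactants: 14 O-benzyl ether of the target
Product: 15 target CNP0183104.1
Conditions: H2 (1 atm), 10% Pd/C, EtOAc/EtOH, rt
Reagents that add atoms: none
Why: Hydrogenolysis of an aryl benzyl ether under neutral conditions; the lactones, the aryl methyl ethers and the diaryl ether should be inert, and no stereocentre is touched.

Compound list
1 | 3,4-dimethoxybenzaldehyde | COc1ccc(C=O)cc1OC | starting material
2 | dimethyl succinate | COC(=O)CCC(=O)OC | starting material
3 | (E)-4-(3,4-dimethoxyphenyl)-3-(methoxycarbonyl)but-3-enoic acid | COC(=O)/C(=C/c1ccc(OC)c(OC)c1)CC(=O)O | intermediate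
4 | (S)-4-(3,4-dimethoxyphenyl)-3-(methoxycarbonyl)butanoic acid | OC(=O)C[C@H](Cc1ccc(OC)c(OC)c1)C(=O)OC | intermediate
5 | (S)-4-(3,4-dimethoxyphenyl)-3-(hydroxymethyl)butanoic acid (hydroxy acid, not isolated) | OC(=O)C[C@H](Cc1ccc(OC)c(OC)c1)CO | intermediate
6 | (S)-4-(3,4-dimethoxybenzyl)dihydrofuran-2(3H)-one | COc1ccc(C[C@@H]2COC(=O)C2)cc1OC | intermediate
7 | 5-bromovanillin (3-bromo-4-hydroxy-5-methoxybenzaldehyde) | COc1cc(C=O)cc(Br)c1O | starting material
8 | 4-(benzyloxy)-3-bromo-5-methoxybenzaldehyde | COc1cc(C=O)cc(Br)c1OCc1ccccc1 | intermediate
9 | vanillin (4-hydroxy-3-methoxybenzaldehyde) | COc1cc(C=O)ccc1O | starting material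
10 | 4-(benzyloxy)-3-(4-formyl-2-methoxyphenoxy)-5-methoxybenzaldehyde | O=Cc1ccc(Oc2cc(C=O)cc(OC)c2OCc2ccccc2)c(OC)c1 | intermediate
11 | [4-(benzyloxy)-3-[4-(hydroxymethyl)-2-methoxyphenoxy]-5-methoxyphenyl]methanol | OCc1ccc(Oc2cc(CO)cc(OC)c2OCc2ccccc2)c(OC)c1 | intermediate
12 | 2-(benzyloxy)-5-(bromomethyl)-1-[4-(bromomethyl)-2-methoxyphenoxy]-3-methoxybenzene | BrCc1ccc(Oc2cc(CBr)cc(OC)c2OCc2ccccc2)c(OC)c1 | intermediate
13 | lithium (S)-4-(3,4-dimethoxybenzyl)-4,5-dihydrofuran-2-olate (lithium enolate of 6, not isolated) | COc1ccc(C[C@@H]2COC([O-])=C2)cc1OC.[Li+] | intermediate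
14 | O-benzyl ether of the target: (3S,4S)-3-[4-(benzyloxy)-3-methoxy-5-[2-methoxy-4-[[(3S,4S)-4-(3,4-dimethoxybenzyl)-2-oxotetrahydrofuran-3-yl]methyl]phenoxy]benzyl]-4-(3,4-dimethoxybenzyl)dihydrofuran-2(3H)-one | COc1ccc(C[C@@H]2COC(=O)[C@H]2Cc2ccc(Oc3cc(C[C@@H]4C(=O)OC[C@H]4Cc4ccc(OC)c(OC)c4)cc(OC)c3OCc3ccccc3)c(OC)c2)cc1OC | intermediate
15 | CNP0183104.1: (3S,4S)-4-(3,4-dimethoxybenzyl)-3-[4-hydroxy-3-methoxy-5-[2-methoxy-4-[[(3S,4S)-4-(3,4-dimethoxybenzyl)-2-oxotetrahydrofuran-3-yl]methyl]phenoxy]benzyl]dihydrofuran-2(3H)-one | COc1ccc(C[C@@H]2COC(=O)[C@H]2Cc2ccc(Oc3cc(C[C@@H]4C(=O)OC[C@H]4Cc4ccc(OC)c(OC)c4)cc(OC)c3O)c(OC)c2)cc1OC | target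

Total step count: 9 (steps 1–3 make the lactone, steps 4–7 the dibromide, steps 8–9 join and deprotect).
Longest linear sequence: 6 steps (4, 5, 6, 7, 8, 9, from 5-bromovanillin); the lactone arm needs 5 (1, 2, 3, 8, 9).

Steps most likely to fail

Step 8. The electron-rich bis(benzyl bromide) may ionise and self-condense, or be used up by proton transfer or O-alkylation, before its second arm has reacted. The mono-alkylated bromide would then accumulate or decompose and the two-fold alkylation would stay incomplete. The fallback sets out from 6 and 10 and makes the same two C3–CH2 bonds by a two-directional aldol addition, avoiding benzylic halides altogether. Enolate 13 (LiHMDS, THF, −78 °C) should add to both formyl groups of dialdehyde 10 anti to the C4 substituent. This would give the bis-aldol adduct F1: compound 14 with a hydroxyl on each benzylic carbon attached to C3, lactones trans as in 14, carbinol centres as a mixture of epimers. Hydrogenolysis (H2, Pd/C, AcOH, cat. HClO4, rt) should then remove both benzylic hydroxyls and the O-benzyl group together, and the fallback comes back to the route at 15. Steps 6, 7 and 9 are then not needed.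

Step 5. Both partners are ortho-substituted and the phenoxide of vanillin is deactivated by its para-formyl group, so C–O coupling may be slower than hydrodebromination of 8 and catalyst decay. The fallback sets out from 7 and replaces the copper coupling by a nucleophilic aromatic substitution. Copper-mediated hydrolysis of the bromide (Cu powder, aq. NaOH, reflux; then HCl) should give 3,4-dihydroxy-5-methoxybenzaldehyde F2, which is also available commercially. Regioselective benzylation of its more acidic 4-hydroxyl (BnBr 1 equiv, NaHCO3, NaI cat., DMF, 40 °C) should give 4-(benzyloxy)-3-hydroxy-5-methoxybenzaldehyde F3. Its phenoxide should then displace fluoride from commercial 4-fluoro-3-methoxybenzaldehyde, activated by the para-formyl group (K2CO3, DMF, 120 °C), and the fallback comes back to the route at 10.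

Step 2. Facial discrimination in the hydrogenation may be incomplete, or the sense of induction may be opposite to the one expected. Because two lactone units are joined in step 8, any (R)-lactone would be carried into diastereomeric dimers that are hard to remove. The fallback sets out from 3 and replaces catalyst control by classical resolution. Hydrogenation over an achiral catalyst (H2, Pd/C, MeOH) should give racemic 4-(3,4-dimethoxyphenyl)-3-(methoxycarbonyl)butanoic acid F4. Fractional crystallisation of its salt with 1-phenylethylamine of the appropriate hand should give the 1-phenylethylammonium salt of the (S)-acid F5; the enantiomer of the amine that precipitates this acid is fixed in a salt screen. Acidification of the salt comes back to the route at 4.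

Further compounds
F1 | step 8 | bis-aldol adduct: 14 with OH on each benzylic carbon attached to C3 (trans lactones as in 14, carbinol epimers) | COc1ccc(C[C@@H]2COC(=O)[C@H]2C(O)c2ccc(Oc3cc(C(O)[C@@H]4C(=O)OC[C@H]4Cc4ccc(OC)c(OC)c4)cc(OC)c3OCc3ccccc3)c(OC)c2)cc1OC
F2 | step 5 | 3,4-dihydroxy-5-methoxybenzaldehyde | COc1cc(C=O)cc(O)c1O
F3 | step 5 | 4-(benzyloxy)-3-hydroxy-5-methoxybenzaldehyde | COc1cc(C=O)cc(O)c1OCc1ccccc1
F4 | step 2 | racemic 4-(3,4-dimethoxyphenyl)-3-(methoxycarbonyl)butanoic acid | OC(=O)CC(Cc1ccc(OC)c(OC)c1)C(=O)OC
F5 | step 2 | 1-phenylethylammonium (S)-4-(3,4-dimethoxyphenyl)-3-(methoxycarbonyl)butanoate (the SMILES omits the hand of the amine) | [O-]C(=O)C[C@H](Cc1ccc(OC)c(OC)c1)C(=O)OC.CC([NH3+])c1ccccc1
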